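**Plan** (numbering: ring C1 = CMe2, C2, C3, C4, C5 = C–CH3, C6; chain C7–C15; butenolide C16–C19)
1. Retrosynthesis first cuts the C10=C11 alkene (cross-metathesis) into a western C15 vinyl carbinol and an eastern allyl butenolide; then, in the west, the ring bonds C1–C2 and C3–C4 are cut together, a retro-[4+2] that removes the unsubstituted C2–C3 unit as an ethylene equivalent.
2. Enabling feature: the six-membered ring has a single C=C (C5=C6, tetrasubstituted) flanked by the ring CH2 (C4) and the CMe2 carbon (C1), with a bare CH2–CH2 opposite it. This is the cyclohexene retron of the diene CH2=C(Me)–C(R)=CMe2 plus ethylene; acrolein ethylene acetal stands in for ethylene and its formyl carbon is excised afterwards.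
3. Forward, west: 2-bromopropene, 1,1-dimethylallene and methyl acetoacetate are joined by palladium to the acyclic diene, the ring is closed in step 3, the helper carbon is removed, and the chain is extended to the (E)-allylic alcohol and on to the tertiary carbinol.
4. Forward, east: carbomagnesiation and iodination of propargyl alcohol fix the C13=C14 geometry, opening of methyl (S)-glycidate makes C14–C15, and the butenolide is closed by Dieckmann condensation and then hydroxymethylated.
5. Stereochemistry: C9 (S) from Sharpless epoxidation with L-(+)-diethyl tartrate and reductive epoxide opening; C16 (S) from methyl (S)-glycidate; 13Z from the chelated alkenylmagnesium intermediate; 10E from cross-metathesis.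

Key step: step 3

Remark: compounds 4, 7 and 8 are racemic; their stereocentres are erased in steps 2 and 4, so neither the orientation of the dienophile nor its facial selectivity needs control.

Step 1
Reactants: 1 2-bromopropene; 2 3-methylbuta-1,2-diene; 3 methyl acetoacetate
Product: 4 methyl 2-acetyl-5-methyl-4-(propan-2-ylidene)hex-5-enoate (racemic)
Conditions: NaH, Pd(dba)2 (5 mol%), dppe (5 mol%), THF, 65 °C, sealed tube
Reagents that add atoms: none
Why: Palladium-catalysed three-component coupling (carbopalladation of an allene): after oxidative addition of 1 to zerovalent palladium the isopropenyl group adds to the central allene carbon, and the soft sodium enolate attacks the resulting π-allyl complex at its unsubstituted CH2 terminus, which should give the diene with the isopropylidene end.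

Step 2
Reactants: 4 methyl 2-acetyl-5-methyl-4-(propan-2-ylidene)hex-5-enoate
Product: 5 6-methyl-5-(propan-2-ylidene)hept-6-en-2-one
Conditions: LiCl, H2O, DMSO, 150 °C
Reagents that add atoms: none
Why: Krapcho dealkoxycarbonylation (chloride attack on the ester methyl group, loss of CO2) should leave the methyl ketone under neutral conditions that do not touch the diene.

Step 3
Reactants: 5 6-methyl-5-(propan-2-ylidene)hept-6-en-2-one; 6 2-vinyl-1,3-dioxolane
Product: 8 2,2,4-trimethyl-3-(3-oxobutyl)cyclohex-3-ene-1-carbaldehyde (racemic), via dioxolane cycloadduct 7 (not isolated)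
Conditions: TfOH (5 mol%), CH2Cl2, −78 °C; then 1 M HCl, THF, 23 °C
Reagents that add atoms: water, O
Why: Ionic Diels–Alder reaction: TfOH opens the dioxolane of 6 to a 1-alkoxyallyl cation whose terminal CH2 is attacked by the CH2 terminus of diene 5 (first ring bond), leaving an enol ether tethered to a fully substituted allyl cation; the enol ether carbon then closes onto the CMe2 terminus (second ring bond, creating the quaternary carbon), the oxocarbenium ion is recaptured as the dioxolane 7, and the acidic work-up hydrolyses it to aldehyde 8. The closest known reaction type is the acid-catalysed cycloaddition of acrolein acetals to 1,3-dienes, a stepwise cationic [4+2] that does not need the planar s-cis diene which the inner methyl group of the CMe2 terminus disfavours in thermal cycloadditions. The cyclohexene closes as an intermolecular [4+2] annulation whose ring-closing event is a 6-endo cation–olefin cyclisation; closure at the other allyl terminus would give a cyclobutane and is not expected. The one new stereocentre (the CH that carries the acetal, then the formyl group) forms as a racemate and needs no control because it becomes a CH2 in step 4, and the same holds for the orientation of the dienophile, which the cationic pathway nevertheless fixes by passing through the tertiary allyl cation. The selectivity needed is chemoselectivity for ionisation of the acetal over protonation of the electron-rich diene or activation of the ketone, which the higher basicity of the acetal oxygens, the catalytic amount of acid and the low temperature should secure.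

Step 4
Reactants: 8 2,2,4-trimethyl-3-(3-oxobutyl)cyclohex-3-ene-1-carbaldehyde
Product: 9 4-(2,6,6-trimethylcyclohex-1-en-1-yl)butan-2-one
Conditions: RhCl(PPh3)3 (1.1 equiv), toluene, 110 °C
Reagents that add atoms: none
Why: Tsuji–Wilkinson decarbonylation (oxidative addition of the formyl C–H bond to monovalent rhodium, CO extrusion, C–H reductive elimination) should replace CHO by H, which removes the helper carbon and the only stereocentre while ketone and tetrasubstituted alkene stay untouched.

Step 5
Reactants: 9 4-(2,6,6-trimethylcyclohex-1-en-1-yl)butan-2-one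
Product: 10 ethyl (2E)-3-methyl-5-(2,6,6-trimethylcyclohex-1-en-1-yl)pent-2-enoate
Conditions: (EtO)2P(O)CH2CO2Et, NaH, THF, 0 → 65 °C; chromatography
Reagents that add atoms: triethyl phosphonoacetate, CCOC(=O)CP(=O)(OCC)OCC
Why: Horner–Wadsworth–Emmons olefination of the methyl ketone should favour the (E)-enoate (ester trans to the larger CH2CH2R group), and the minor (Z)-isomer is to be removed by chromatography.

Step 6
Reactants: 10 ethyl (2E)-3-methyl-5-(2,6,6-trimethylcyclohex-1-en-1-yl)pent-2-enoate
Product: 11 (2E)-3-methyl-5-(2,6,6-trimethylcyclohex-1-en-1-yl)pent-2-en-1-ol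
Conditions: i-Bu2AlH (2.5 equiv), CH2Cl2, −78 °C
Reagents that add atoms: none
Why: 1,2-Reduction of the conjugated ester by i-Bu2AlH at low temperature should give the allylic alcohol without affecting either alkene.

Step 7
Reactants: 11 (2E)-3-methyl-5-(2,6,6-trimethylcyclohex-1-en-1-yl)pent-2-en-1-ol
Product: 12 [(2S,3S)-3-methyl-3-[2-(2,6,6-trimethylcyclohex-1-en-1-yl)ethyl]oxiran-2-yl]methanol
Conditions: Ti(OiPr)4 (10 mol%), L-(+)-diethyl tartrate (12 mol%), t-BuOOH, 4 Å molecular sieves, CH2Cl2, −20 °C
Reagents that add atoms: tert-butyl hydroperoxide, CC(C)(C)OO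
Why: Sharpless asymmetric epoxidation: with L-(+)-diethyl tartrate the titanium tartrate complex should deliver oxygen to the face of the (E)-allylic alcohol that gives the (2S,3S)-epoxide (the geraniol sense), and only the alkene of the allylic alcohol is epoxidised.

Step 8
Reactants: 12 [(2S,3S)-3-methyl-3-[2-(2,6,6-trimethylcyclohex-1-en-1-yl)ethyl]oxiran-2-yl]methanol
Product: 14 (3S)-3-methyl-5-(2,6,6-trimethylcyclohex-1-en-1-yl)pent-1-en-3-ol, via epoxy iodide 13 (not isolated)
Conditions: PPh3, I2, imidazole, Et2O/MeCN, 0 °C; then Zn, AcOH, EtOH, 23 °C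
Reagents that add atoms: iodine, II (its atom is held only in intermediate 13)
Why: Appel-type iodination of the primary alcohol followed by zinc-mediated reductive opening of the 2,3-epoxy iodide should give the tertiary vinyl carbinol; the C–O bond at the quaternary carbon is not broken, so its configuration is carried over as (S).

Step 9
Reactants: 15 prop-2-yn-1-ol
Product: 17 (2Z)-2-(iodomethylidene)pent-4-en-1-ol, via cyclic alkenylmagnesium alkoxide 16 (not isolated)
Conditions: CH2=CHCH2MgBr (2.5 equiv), CuI (10 mol%), Et2O, 0 → 23 °C; then I2, THF, −78 → 0 °C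
Reagents that add atoms: allylmagnesium bromide, C=CC[Mg]Br; iodine, II
Why: Copper-catalysed anti-carbomagnesiation of propargyl alcohol places the allyl group on the internal carbon and magnesium, held in a five-membered chelate by the alkoxide, cis to the CH2O group, so that iodinolysis with retention should fix the (Z)-geometry needed for C13=C14.

Step 10
Reactants: 17 (2Z)-2-(iodomethylidene)pent-4-en-1-ol
Product: 18 tert-butyl{[(2Z)-2-(iodomethylidene)pent-4-en-1-yl]oxy}dimethylsilane
Conditions: TBSCl, imidazole, CH2Cl2, 23 °C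
Reagents that add atoms: tert-butyldimethylsilyl chloride, CC(C)(C)[Si](C)(C)Cl
Why: Standard silylation of the primary allylic alcohol protects it for the organometallic step.

Step 11
Reactants: 18 tert-butyl{[(2Z)-2-(iodomethylidene)pent-4-en-1-yl]oxy}dimethylsilane; 19 methyl (2S)-oxirane-2-carboxylate
Product: 22 methyl (2S,4Z)-2-acetoxy-5-{[tert-butyl(dimethyl)silyl]oxymethyl}octa-4,7-dienoate, via alkenylmagnesium chloride 20 (not isolated), via chloromagnesium alkoxide 21 (not isolated)
Conditions: i-PrMgCl·LiCl, THF, 0 → 23 °C; CuI (10 mol%), 19, −40 °C; then Ac2O, −40 → 0 °C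
Reagents that add atoms: acetic anhydride, CC(=O)OC(C)=O; isopropylmagnesium chloride, CC(C)[Mg]Cl (Mg and Cl are held only in intermediates 20 and 21)
Why: Stereoretentive iodine–magnesium exchange gives the alkenyl Grignard reagent, which under copper catalysis should open the glycidate at its CH2 terminus (SN2, the stereocentre of 19 is not touched and becomes C16, S), and the magnesium alkoxide is acetylated in the same flask.

Step 12
Reactants: 22 methyl (2S,4Z)-2-acetoxy-5-{[tert-butyl(dimethyl)silyl]oxymethyl}octa-4,7-dienoate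
Product: 23 (5S)-5-[(2Z)-3-{[tert-butyl(dimethyl)silyl]oxymethyl}hexa-2,5-dien-1-yl]-4-hydroxyfuran-2(5H)-one
Conditions: LiN(SiMe3)2 (2.5 equiv), THF, −78 → −20 °C; then 1 M HCl, 0 °C
Reagents that add atoms: none
Why: Dieckmann condensation of the acetate enolate onto the methyl ester should give the tetronic acid; at low temperature the amide base removes an acetate CH3 proton in preference to the hindered C–H of the stereocentre, so the (S)-configuration should be kept.

Step 13
Reactants: 23 (5S)-5-[(2Z)-3-{[tert-butyl(dimethyl)silyl]oxymethyl}hexa-2,5-dien-1-yl]-4-hydroxyfuran-2(5H)-one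
Product: 24 (2S)-2-[(2Z)-3-{[tert-butyl(dimethyl)silyl]oxymethyl}hexa-2,5-dien-1-yl]-5-oxo-2,5-dihydrofuran-3-yl trifluoromethanesulfonate
Conditions: Tf2O, i-Pr2NEt, CH2Cl2, −78 °C
Reagents that add atoms: triflic anhydride, O=S(=O)(OS(=O)(=O)C(F)(F)F)C(F)(F)F
Why: O-Sulfonylation of the acidic vinylogous acid should give the enol triflate needed for cross-coupling.

Step 14
Reactants: 24 (2S)-2-[(2Z)-3-{[tert-butyl(dimethyl)silyl]oxymethyl}hexa-2,5-dien-1-yl]-5-oxo-2,5-dihydrofuran-3-yl trifluoromethanesulfonate
Product: 25 (5S)-5-[(2Z)-3-{[tert-butyl(dimethyl)silyl]oxymethyl}hexa-2,5-dien-1-yl]-4-(hydroxymethyl)furan-2(5H)-one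
Conditions: Bu3SnCH2OH, Pd(PPh3)4 (5 mol%), LiCl, 1,4-dioxane, 90 °C
Reagents that add atoms: (tributylstannyl)methanol, CCCC[Sn](CCCC)(CCCC)CO
Why: Stille coupling of the electron-poor enol triflate with (tributylstannyl)methanol should transfer the hydroxymethyl group under neutral conditions that do not epimerise the γ-stereocentre.

Step 15
Reactants: 14 (3S)-3-methyl-5-(2,6,6-trimethylcyclohex-1-en-1-yl)pent-1-en-3-ol; 25 (5S)-5-[(2Z)-3-{[tert-butyl(dimethyl)silyl]oxymethyl}hexa-2,5-dien-1-yl]-4-(hydroxymethyl)furan-2(5H)-one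
Product: 26 (5S)-5-[(2Z,5E,7S)-3-{[tert-butyl(dimethyl)silyl]oxymethyl}-7-hydroxy-7-methyl-9-(2,6,6-trimethylcyclohex-1-en-1-yl)nona-2,5-dien-1-yl]-4-(hydroxymethyl)furan-2(5H)-one
Conditions: second-generation Grubbs catalyst (10 mol%), 14 (3 equiv), CH2Cl2, 40 °C
Reagents that add atoms: none
Why: Olefin cross-metathesis between a terminal alkene and a tertiary vinyl carbinol (slow to homodimerise, used in excess) should give the 1,2-disubstituted alkene with (E)-geometry under thermodynamic control, while the tri- and tetrasubstituted alkenes and the butenolide do not take part.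

Step 16
Reactants: 26 (5S)-5-[(2Z,5E,7S)-3-{[tert-butyl(dimethyl)silyl]oxymethyl}-7-hydroxy-7-methyl-9-(2,6,6-trimethylcyclohex-1-en-1-yl)nona-2,5-dien-1-yl]-4-(hydroxymethyl)furan-2(5H)-one
Product: 27 (5S)-5-[(2Z,5E,7S)-7-hydroxy-3-(hydroxymethyl)-7-methyl-9-(2,6,6-trimethylcyclohex-1-en-1-yl)nona-2,5-dien-1-yl]-4-(hydroxymethyl)furan-2(5H)-one
Conditions: HF·pyridine, pyridine, THF, 0 → 23 °C
Reagents that add atoms: none
Why: Cleavage of the primary silyl ether by buffered fluoride should spare the tertiary allylic alcohol and the base-sensitive butenolide.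

**Compound list**
1 | 2-bromopropene | CC(Br)=C | starting material
2 | 3-methylbuta-1,2-diene | CC(C)=C=C | starting material
3 | methyl acetoacetate | COC(=O)CC(C)=O | starting material
4 | methyl 2-acetyl-5-methyl-4-(propan-2-ylidene)hex-5-enoate (racemic) | COC(=O)C(CC(=C(C)C)C(C)=C)C(C)=O | intermediate
5 | 6-methyl-5-(propan-2-ylidene)hept-6-en-2-one | CC(=O)CCC(=C(C)C)C(C)=C | intermediate
6 | 2-vinyl-1,3-dioxolane | C=CC1OCCO1 | starting material
7 | 4-[5-(1,3-dioxolan-2-yl)-2,6,6-trimethylcyclohex-1-en-1-yl]butan-2-one (racemic) | CC(=O)CCC1=C(C)CCC(C2OCCO2)C1(C)C | intermediate (not isolated)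
8 | 2,2,4-trimethyl-3-(3-oxobutyl)cyclohex-3-ene-1-carbaldehyde (racemic) | CC(=O)CCC1=C(C)CCC(C=O)C1(C)C | intermediate
9 | 4-(2,6,6-trimethylcyclohex-1-en-1-yl)butan-2-one | CC(=O)CCC1=C(C)CCCC1(C)C | intermediate
10 | ethyl (2E)-3-methyl-5-(2,6,6-trimethylcyclohex-1-en-1-yl)pent-2-enoate | CCOC(=O)/C=C(\C)CCC1=C(C)CCCC1(C)C | intermediate
11 | (2E)-3-methyl-5-(2,6,6-trimethylcyclohex-1-en-1-yl)pent-2-en-1-ol | OC/C=C(\C)CCC1=C(C)CCCC1(C)C | intermediate
12 | [(2S,3S)-3-methyl-3-[2-(2,6,6-trimethylcyclohex-1-en-1-yl)ethyl]oxiran-2-yl]methanol | OC[C@@H]1O[C@@]1(C)CCC2=C(C)CCCC2(C)C | intermediate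
13 | (2R,3S)-2-(iodomethyl)-3-methyl-3-[2-(2,6,6-trimethylcyclohex-1-en-1-yl)ethyl]oxirane | IC[C@@H]1O[C@@]1(C)CCC2=C(C)CCCC2(C)C | intermediate (not isolated)
14 | (3S)-3-methyl-5-(2,6,6-trimethylcyclohex-1-en-1-yl)pent-1-en-3-ol | CC1=C(CC[C@](C)(O)C=C)C(C)(C)CCC1 | intermediate
15 | prop-2-yn-1-ol | C#CCO | starting material
16 | 4-(prop-2-en-1-yl)-2,5-dihydro-1,2-oxamagnesole (cyclic alkenylmagnesium alkoxide, Mg cis to CH2O) | C=CCC1=C[Mg]OC1 | intermediate (not isolated)
17 | (2Z)-2-(iodomethylidene)pent-4-en-1-ol | OC/C(=C\I)CC=C | intermediate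
18 | tert-butyl{[(2Z)-2-(iodomethylidene)pent-4-en-1-yl]oxy}dimethylsilane | CC(C)(C)[Si](C)(C)OC/C(=C\I)CC=C | intermediate
19 | methyl (2S)-oxirane-2-carboxylate | COC(=O)[C@@H]1CO1 | starting material
20 | chloro{(Z)-2-{[tert-butyl(dimethyl)silyl]oxymethyl}penta-1,4-dien-1-yl}magnesium | CC(C)(C)[Si](C)(C)OC/C(=C\[Mg]Cl)CC=C | intermediate (not isolated)
21 | chloromagnesium alkoxide of methyl (2S,4Z)-5-{[tert-butyl(dimethyl)silyl]oxymethyl}-2-hydroxyocta-4,7-dienoate | COC(=O)[C@@H](O[Mg]Cl)C/C=C(\CO[Si](C)(C)C(C)(C)C)CC=C | intermediate (not isolated)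
22 | methyl (2S,4Z)-2-acetoxy-5-{[tert-butyl(dimethyl)silyl]oxymethyl}octa-4,7-dienoate | COC(=O)[C@@H](OC(C)=O)C/C=C(\CO[Si](C)(C)C(C)(C)C)CC=C | intermediate
23 | (5S)-5-[(2Z)-3-{[tert-butyl(dimethyl)silyl]oxymethyl}hexa-2,5-dien-1-yl]-4-hydroxyfuran-2(5H)-one | C=CC/C(CO[Si](C)(C)C(C)(C)C)=C/C[C@@H]1OC(=O)C=C1O | intermediate
24 | (2S)-2-[(2Z)-3-{[tert-butyl(dimethyl)silyl]oxymethyl}hexa-2,5-dien-1-yl]-5-oxo-2,5-dihydrofuran-3-yl trifluoromethanesulfonate | C=CC/C(CO[Si](C)(C)C(C)(C)C)=C/C[C@@H]1OC(=O)C=C1OS(=O)(=O)C(F)(F)F | intermediate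
25 | (5S)-5-[(2Z)-3-{[tert-butyl(dimethyl)silyl]oxymethyl}hexa-2,5-dien-1-yl]-4-(hydroxymethyl)furan-2(5H)-one | C=CC/C(CO[Si](C)(C)C(C)(C)C)=C/C[C@@H]1OC(=O)C=C1CO | intermediate
26 | (5S)-5-[(2Z,5E,7S)-3-{[tert-butyl(dimethyl)silyl]oxymethyl}-7-hydroxy-7-methyl-9-(2,6,6-trimethylcyclohex-1-en-1-yl)nona-2,5-dien-1-yl]-4-(hydroxymethyl)furan-2(5H)-one | CC1=C(CC[C@](C)(O)/C=C/C/C(CO[Si](C)(C)C(C)(C)C)=C/C[C@@H]2OC(=O)C=C2CO)C(C)(C)CCC1 | intermediate
27 | (5S)-5-[(2Z,5E,7S)-7-hydroxy-3-(hydroxymethyl)-7-methyl-9-(2,6,6-trimethylcyclohex-1-en-1-yl)nona-2,5-dien-1-yl]-4-(hydroxymethyl)furan-2(5H)-one | CC1=C(CC[C@](C)(O)/C=C/C/C(=C/C[C@@H]2OC(=O)C=C2CO)CO)C(C)(C)CCC1 | target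

**Count**
Total step count: 16. Longest linear sequence: 10 steps (steps 1–8, 15, 16); the eastern branch (steps 9–14) has 6 steps.

**Steps most likely to fail**

Step 3. The electron-rich diene may be protonated and oligomerise or isomerise, or the allyl cation may lose a proton before the second bond closes at the hindered CMe2 terminus. The fallback sets out from ketone 5 and closes the ring under neutral conditions by cycloaddition with nitroethylene (freshly made from 2-nitroethanol and phthalic anhydride; toluene, 23 → 60 °C). This should give 4-(2,6,6-trimethyl-5-nitrocyclohex-1-en-1-yl)butan-2-one F1 (either orientation of the nitro group converges). Radical denitration (Bu3SnH, AIBN, toluene, 110 °C) then returns to the route at compound 9, so that step 4 is not needed.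

Step 15. The catalyst may be deactivated and the skipped diene may migrate under ruthenium hydride catalysis in the presence of the hydroxymethyl butenolide, giving incomplete conversion or isomer mixtures that are hard to separate. The fallback moves the union ahead of the butenolide construction. It sets out from carbinol 14 and the robust acetoxy ester 22, which are joined by cross-metathesis (second-generation Grubbs catalyst, CH2Cl2, 40 °C) to methyl (2S,4Z,7E,9S)-2-acetoxy-5-{[tert-butyl(dimethyl)silyl]oxymethyl}-9-hydroxy-9-methyl-11-(2,6,6-trimethylcyclohex-1-en-1-yl)undeca-4,7-dienoate F4. Dieckmann condensation (LiN(SiMe3)2, 3.5 equiv, THF, −78 → −20 °C) should give the tetronic acid (5S)-5-[(2Z,5E,7S)-3-{[tert-butyl(dimethyl)silyl]oxymethyl}-7-hydroxy-7-methyl-9-(2,6,6-trimethylcyclohex-1-en-1-yl)nona-2,5-dien-1-yl]-4-hydroxyfuran-2(5H)-one F5. Selective sulfonylation of the acidic enol (Tf2O, i-Pr2NEt, CH2Cl2, −78 °C) gives the corresponding enol triflate F6. Stille coupling with Bu3SnCH2OH (Pd(PPh3)4, LiCl, 1,4-dioxane, 90 °C) comes back to the route at compound 26.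

Step 4. Oxidative addition at the hindered formyl group next to the quaternary carbon may be slow, and β-hydride elimination from the alkylrhodium intermediate may give ring alkenes. The fallback sets out from aldehyde 8. Pinnick oxidation (NaClO2, NaH2PO4, 2-methylbut-2-ene, t-BuOH/H2O) would give 2,2,4-trimethyl-3-(3-oxobutyl)cyclohex-3-ene-1-carboxylic acid F2. Coupling with N-hydroxypyridine-2-thione (DCC, DMAP, CH2Cl2, dark) would give the Barton ester 2-thioxopyridin-1(2H)-yl 2,2,4-trimethyl-3-(3-oxobutyl)cyclohex-3-ene-1-carboxylate F3. Photolysis with t-BuSH (visible light, toluene, 23 °C) effects reductive radical decarboxylation and comes back to the route at compound 9.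

**Further compounds**
F1 | step 3 | 4-(2,6,6-trimethyl-5-nitrocyclohex-1-en-1-yl)butan-2-one (racemic) | CC(=O)CCC1=C(C)CCC([N+](=O)[O-])C1(C)C
F2 | step 4 | 2,2,4-trimethyl-3-(3-oxobutyl)cyclohex-3-ene-1-carboxylic acid (racemic) | CC(=O)CCC1=C(C)CCC(C(=O)O)C1(C)C
F3 | step 4 | 2-thioxopyridin-1(2H)-yl 2,2,4-trimethyl-3-(3-oxobutyl)cyclohex-3-ene-1-carboxylate (racemic) | CC(=O)CCC1=C(C)CCC(C(=O)On2ccccc2=S)C1(C)C
F4 | step 15 | methyl (2S,4Z,7E,9S)-2-acetoxy-5-{[tert-butyl(dimethyl)silyl]oxymethyl}-9-hydroxy-9-methyl-11-(2,6,6-trimethylcyclohex-1-en-1-yl)undeca-4,7-dienoate | COC(=O)[C@@H](OC(C)=O)C/C=C(\CO[Si](C)(C)C(C)(C)C)C/C=C/[C@@](C)(O)CCC1=C(C)CCCC1(C)C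
F5 | step 15 | (5S)-5-[(2Z,5E,7S)-3-{[tert-butyl(dimethyl)silyl]oxymethyl}-7-hydroxy-7-methyl-9-(2,6,6-trimethylcyclohex-1-en-1-yl)nona-2,5-dien-1-yl]-4-hydroxyfuran-2(5H)-one | CC1=C(CC[C@](C)(O)/C=C/C/C(CO[Si](C)(C)C(C)(C)C)=C/C[C@@H]2OC(=O)C=C2O)C(C)(C)CCC1
F6 | step 15 | (2S)-2-[(2Z,5E,7S)-3-{[tert-butyl(dimethyl)silyl]oxymethyl}-7-hydroxy-7-methyl-9-(2,6,6-trimethylcyclohex-1-en-1-yl)nona-2,5-dien-1-yl]-5-oxo-2,5-dihydrofuran-3-yl trifluoromethanesulfonate | CC1=C(CC[C@](C)(O)/C=C/C/C(CO[Si](C)(C)C(C)(C)C)=C/C[C@@H]2OC(=O)C=C2OS(=O)(=O)C(F)(F)F)C(C)(C)CCC1
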